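The cyclohexa-2,4-dienone ring (C1 carbonyl, C2 bearing the isoindolinone, C3 bearing OH, C6 diprenyl) is built late, from a vinylketene and an ynol ether. Heating 3-methyl-4,4-diprenylcyclobutenone with an enantiopure 3-(ethoxyethynyl)isoindolinone should trigger a Danheiser-type cascade (4π opening, [2+2], 4π opening, 6π closure) that forms the C1–C2, C3–C4 and C1–C6 bonds in one operation. It exploits the 1,3-relationship of the C1 and C3 oxygens, which matches the polarity of ketene and ynol ether, and the quaternary C6, which blocks aromatisation. The alkyne already carries the stereocentre, set by Ellman sulfinimine alkynylation; enol ether hydrolysis finishes the synthesis.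

Key step: step 7

Remark: 5-methylhex-4-enoic acid, methyl 2-formyl-3-methoxybenzoate and ethoxyacetylene (sold as a hexane solution) are taken as catalogue compounds.

**Step 1**
Reactants: 1 5-methylhex-4-enoic acid; 2 prenyl bromide (1-bromo-3-methylbut-2-ene)
Product: 3 5-methyl-2-(3-methylbut-2-en-1-yl)hex-4-enoic acid
Conditions: LiN(iPr)2 (2.2 equiv), THF/DMPU, 0 °C; then 2, 0 °C → rt; 1 M HCl work-up
Reagents that add atoms: none
Why: Alkylation of the lithium enediolate of a carboxylic acid (acid dianion alkylation) by SN2 at the primary carbon of the allylic bromide should give the α,α-diprenylated acetic acid, which is achiral because both prenyl groups are identical.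

**Step 2**
Reactants: 3 5-methyl-2-(3-methylbut-2-en-1-yl)hex-4-enoic acid; 4 ethoxyacetylene
Product: 7 3-ethoxy-4,4-bis(3-methylbut-2-en-1-yl)cyclobut-2-en-1-one, via acid chloride 5 (not isolated), via diprenylketene 6 (not isolated)
Conditions: (COCl)2, DMF (cat.), CH2Cl2, 0 °C → rt, evaporate; then 4 (2 equiv), Et3N, MeCN, rt → 45 °C
Reagents that add atoms: none
Why: Dehydrochlorination of the α,α-disubstituted acid chloride by Et3N gives the dialkylketene, which should undergo the known regioselective ketene–alkoxyalkyne [2+2] cycloaddition (ketene carbonyl carbon to the nucleophilic CH terminus of the ynol ether) to the 3-ethoxycyclobutenone, the prenyl alkenes being too close to the ketene for an intramolecular [2+2].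

**Step 3**
Reactants: 7 3-ethoxy-4,4-bis(3-methylbut-2-en-1-yl)cyclobut-2-en-1-one
Product: 9 3-methyl-4,4-bis(3-methylbut-2-en-1-yl)cyclobut-2-en-1-one, via carbinol adduct 8 (not isolated)
Conditions: MeLi, Et2O, −78 °C; then 1 M aq. HCl, 0 °C → rt (short contact)
Reagents that add atoms: methyllithium, [Li]C; water, O
Why: 1,2-Addition of MeLi to the vinylogous ester carbonyl and acid-mediated 1,3-carbonyl transposition (Stork–Danheiser type: ionisation of the tertiary allylic alcohol, attack of water at the ethoxy-bearing carbon, loss of ethanol) should place the methyl group on C3 and the carbonyl next to the diprenyl carbon, the brief contact with cold dilute acid sparing the prenyl groups.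

**Step 4**
Reactants: 10 methyl 2-formyl-3-methoxybenzoate; 11 (S)-2-methylpropane-2-sulfinamide
Product: 12 methyl 2-[(E)-{[(S)-2-methylpropane-2-sulfinyl]imino}methyl]-3-methoxybenzoate
Conditions: CuSO4 (anhydrous, desiccant), CH2Cl2, rt → 40 °C
Reagents that add atoms: none
Why: Condensation of the aldehyde with the sulfinamide over a desiccant (Ellman imine formation) should give the E-configured N-sulfinyl aldimine and leave the methyl ester untouched.

**Step 5**
Reactants: 12 methyl 2-[(E)-{[(S)-2-methylpropane-2-sulfinyl]imino}methyl]-3-methoxybenzoate; 4 ethoxyacetylene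
Product: 14 methyl 2-[(1R)-3-ethoxy-1-{[(S)-2-methylpropane-2-sulfinyl]amino}prop-2-yn-1-yl]-3-methoxybenzoate, via ethoxyethynylmagnesium bromide 13 (not isolated)
Conditions: 4, EtMgBr (Et2O solution), 0 °C; then 12, CH2Cl2, −78 → −30 °C; sat. aq. NH4Cl at −30 °C; chromatography
Reagents that add atoms: none
Why: Addition of the alkynyl Grignard reagent to the Ellman N-sulfinyl aldimine in CH2Cl2 should run through the six-membered chair transition state in which magnesium bridges the sulfinyl oxygen, so that the (S)-configured sulfur directs the alkynyl group to the Re face of the C=N bond and sets the (R)-configured carbon, the minor diastereomer being removed by chromatography and the ester being inert at this temperature.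

**Step 6**
Reactants: 14 methyl 2-[(1R)-3-ethoxy-1-{[(S)-2-methylpropane-2-sulfinyl]amino}prop-2-yn-1-yl]-3-methoxybenzoate
Product: 16 (3R)-3-(ethoxyethynyl)-4-methoxy-2,3-dihydro-1H-isoindol-1-one, via N-sulfinyl lactam 15 (not isolated)
Conditions: NaOMe (1 equiv), MeOH/THF, 0 °C → rt; pH 7 buffer work-up
Reagents that add atoms: none
Why: Methoxide should induce 5-exo-trig lactamisation of the sulfinamide nitrogen onto the ortho ester and then take the sulfinyl group from the resulting N-acyl sulfinamide by nucleophilic substitution at sulfur (sulfinyl transfer, as known for N-sulfinyl oxazolidinones), which frees the lactam N–H without acid, so that the acid-labile ynol ether survives and the stereocentre, not involved in either event, is retained.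

**Step 7**
Reactants: 9 3-methyl-4,4-bis(3-methylbut-2-en-1-yl)cyclobut-2-en-1-one (1.5 equiv); 16 (3R)-3-(ethoxyethynyl)-4-methoxy-2,3-dihydro-1H-isoindol-1-one
Product: 20 (3S)-3-[2-ethoxy-4-methyl-5,5-bis(3-methylbut-2-en-1-yl)-6-oxocyclohexa-1,3-dien-1-yl]-4-methoxy-2,3-dihydro-1H-isoindol-1-one, via vinylketene 17 (not isolated), via vinylcyclobutenone adduct 18 (not isolated), via dienylketene 19 (not isolated)
Conditions: toluene (0.5 M), 80 °C, sealed tube, argon
Reagents that add atoms: none
Why: Thermal 4π electrocyclic opening of cyclobutenone 9 gives vinylketene 17, whose electrophilic carbonyl carbon is attacked by the nucleophilic β-carbon of ynol ether 16 in a regioselective [2+2] cycloaddition, after which the 4-vinylcyclobutenone 18 opens again (4π) to dienylketene 19, which closes by thermal disrotatory 6π electrocyclisation onto the diprenyl-bearing terminus. The closest known reaction is the Danheiser benzannulation of cyclobutenones with alkoxyalkynes, here arrested at the cyclohexa-2,4-dienone because the ring carbon that would have to lose a proton is quaternary. The six-membered carbocycle is closed by the 6π electrocyclisation (the transient four-membered ring by the [2+2] step), so that the C1–C2, C3–C4 and C1–C6 bonds of the dienone are all new. No new stereocentre remains, since the diprenyl carbon carries two identical groups and the sp3 ring carbon of 18 is destroyed on ring opening, while the isoindolinone centre is a spectator whose descriptor changes from R to S only because the dienone carbon now outranks the aryl carbon. The step needs regioselectivity in the [2+2] (secured by the polarisation of the ynol ether), inward rotation of the vinyl group (secured because ring opening is reversible and only the Z-dienylketene cyclises) and chemoselectivity over intramolecular ketene–prenyl cycloaddition and N–H acylation (secured by the high ketenophilicity of the ynol ether, the excess of 9 and the high concentration).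

**Step 8**
Reactants: 20 (3S)-3-[2-ethoxy-4-methyl-5,5-bis(3-methylbut-2-en-1-yl)-6-oxocyclohexa-1,3-dien-1-yl]-4-methoxy-2,3-dihydro-1H-isoindol-1-one
Product: 21 (3S)-3-[2-hydroxy-4-methyl-5,5-bis(3-methylbut-2-en-1-yl)-6-oxocyclohexa-1,3-dien-1-yl]-4-methoxy-2,3-dihydro-1H-isoindol-1-one (CNP0508988.1)
Conditions: 1 M aq. HCl, THF, rt, stopped at full conversion; pH 4–5 buffer work-up
Reagents that add atoms: water, O
Why: Acid-catalysed hydrolysis of the vinylogous ethyl ester (conjugate addition of water to the O-protonated dienone and loss of ethanol) should free the enolised 1,3-dione, dilute acid at room temperature being too weak to cyclise the prenyl groups or to ionise the bonds at the stereocentre.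

**Compound list**
1 | 5-methylhex-4-enoic acid | CC(C)=CCCC(=O)O | starting material
2 | prenyl bromide (1-bromo-3-methylbut-2-ene) | CC(C)=CCBr | starting material
3 | 5-methyl-2-(3-methylbut-2-en-1-yl)hex-4-enoic acid | CC(C)=CCC(CC=C(C)C)C(=O)O | intermediate
4 | ethoxyacetylene (ethoxyethyne) | CCOC#C | starting material
5 | 5-methyl-2-(3-methylbut-2-en-1-yl)hex-4-enoyl chloride (formed in the flask) | CC(C)=CCC(CC=C(C)C)C(Cl)=O | intermediate
6 | diprenylketene, 5-methyl-2-(3-methylbut-2-en-1-yl)hexa-1,4-dien-1-one (formed in the flask) | CC(C)=CCC(CC=C(C)C)=C=O | intermediate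
7 | 3-ethoxy-4,4-bis(3-methylbut-2-en-1-yl)cyclobut-2-en-1-one | CCOC1=CC(=O)C1(CC=C(C)C)CC=C(C)C | intermediate
8 | 3-ethoxy-1-methyl-4,4-bis(3-methylbut-2-en-1-yl)cyclobut-2-en-1-ol, racemic (formed in the flask) | CCOC1=CC(C)(O)C1(CC=C(C)C)CC=C(C)C | intermediate
9 | 3-methyl-4,4-bis(3-methylbut-2-en-1-yl)cyclobut-2-en-1-one | CC1=CC(=O)C1(CC=C(C)C)CC=C(C)C | intermediate
10 | methyl 2-formyl-3-methoxybenzoate | COC(=O)c1cccc(OC)c1C=O | starting material
11 | (S)-2-methylpropane-2-sulfinamide | CC(C)(C)[S@@](N)=O | starting material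
12 | methyl 2-[(E)-{[(S)-2-methylpropane-2-sulfinyl]imino}methyl]-3-methoxybenzoate | COC(=O)c1cccc(OC)c1/C=N/[S@@](=O)C(C)(C)C | intermediate
13 | ethoxyethynylmagnesium bromide (formed in the flask) | CCOC#C[Mg]Br | intermediate
14 | methyl 2-[(1R)-3-ethoxy-1-{[(S)-2-methylpropane-2-sulfinyl]amino}prop-2-yn-1-yl]-3-methoxybenzoate | COC(=O)c1cccc(OC)c1[C@@H](C#COCC)N[S@@](=O)C(C)(C)C | intermediate
15 | (3R)-3-(ethoxyethynyl)-4-methoxy-2-[(S)-2-methylpropane-2-sulfinyl]-2,3-dihydro-1H-isoindol-1-one (formed in the flask) | COc1cccc2c1[C@@H](C#COCC)N([S@@](=O)C(C)(C)C)C2=O | intermediate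
16 | (3R)-3-(ethoxyethynyl)-4-methoxy-2,3-dihydro-1H-isoindol-1-one | COc1cccc2c1[C@@H](C#COCC)NC2=O | intermediate
17 | vinylketene, 3,7-dimethyl-4-(3-methylbut-2-en-1-yl)octa-1,3,6-trien-1-one (formed in the flask) | O=C=CC(C)=C(CC=C(C)C)CC=C(C)C | intermediate
18 | (3S)-3-{2-ethoxy-3-[6-methyl-3-(3-methylbut-2-en-1-yl)hepta-2,5-dien-2-yl]-4-oxocyclobut-1-en-1-yl}-4-methoxy-2,3-dihydro-1H-isoindol-1-one, both epimers at the sp3 ring carbon (formed in the flask) | COc1cccc2c1[C@@H](C1=C(OCC)C(C(C)=C(CC=C(C)C)CC=C(C)C)C1=O)NC2=O | intermediate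
19 | (3S)-3-[(3E)-3-ethoxy-5,9-dimethyl-6-(3-methylbut-2-en-1-yl)-1-oxodeca-1,3,5,8-tetraen-2-yl]-4-methoxy-2,3-dihydro-1H-isoindol-1-one (formed in the flask) | COc1cccc2c1[C@@H](C(=C=O)/C(OCC)=C\C(C)=C(CC=C(C)C)CC=C(C)C)NC2=O | intermediate
20 | (3S)-3-[2-ethoxy-4-methyl-5,5-bis(3-methylbut-2-en-1-yl)-6-oxocyclohexa-1,3-dien-1-yl]-4-methoxy-2,3-dihydro-1H-isoindol-1-one | COc1cccc2c1[C@@H](C1=C(OCC)C=C(C)C(CC=C(C)C)(CC=C(C)C)C1=O)NC2=O | intermediate
21 | (3S)-3-[2-hydroxy-4-methyl-5,5-bis(3-methylbut-2-en-1-yl)-6-oxocyclohexa-1,3-dien-1-yl]-4-methoxy-2,3-dihydro-1H-isoindol-1-one | COc1cccc2c1[C@@H](C1=C(O)C=C(C)C(CC=C(C)C)(CC=C(C)C)C1=O)NC2=O | target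

**Total step count:** 8
**Longest linear sequence:** 5 steps (steps 1, 2, 3, 7, 8; the branch through steps 4, 5, 6, 7, 8 is equally long)

**Steps most likely to fail**

1. Step 7. The vinylketene may be used up by intramolecular pathways (cycloaddition onto a prenyl alkene, hydrogen shift) or may acylate the lactam N–H before the branched ynol ether intercepts it. The ynol ether may also lose ethylene if a higher temperature proves necessary. Fallback: the annulation is moved to the unhindered parent ynol ether and the isoindolinone is attached afterwards. It sets out from 9, 4 and 10 and comes back to the route at 21. Heating 9 with an excess of 4 (toluene, 80 °C, sealed tube) should give 3-ethoxy-5-methyl-6,6-bis(3-methylbut-2-en-1-yl)cyclohexa-2,4-dien-1-one F1, and dilute aqueous HCl in THF should hydrolyse it to 3-hydroxy-5-methyl-6,6-bis(3-methylbut-2-en-1-yl)cyclohexa-2,4-dien-1-one F2. In parallel, 10 and ammonia in methanol should give racemic 3-hydroxy-4-methoxy-2,3-dihydro-1H-isoindol-1-one F3. F2 and F3 are then joined by an asymmetric amidoalkylation (N-acylimine generated in the flask, chiral BINOL-derived phosphoric acid bearing 2,4,6-triisopropylphenyl groups at the 3,3'-positions, toluene, 4 Å molecular sieves, rt). The catalyst antipode is chosen that delivers the (S)-configured product 21.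

2. Step 6. Sulfinyl transfer to methoxide may stay incomplete, or the base may epimerise or isomerise (propargyl to allenyl) the doubly activated C–H while the N-acyl sulfinamide is present. Fallback: the auxiliary is kept as an N-protecting group through the annulation. It sets out from 14 and comes back at 21. Cyclisation of 14 with LiN(SiMe3)2 (THF, −78 → 0 °C, cold quench) should give the N-sulfinyl lactam 15, which is isolated this time. Heating 15 with 9 (toluene, 80 °C) should give (3S)-3-[2-ethoxy-4-methyl-5,5-bis(3-methylbut-2-en-1-yl)-6-oxocyclohexa-1,3-dien-1-yl]-4-methoxy-2-[(S)-2-methylpropane-2-sulfinyl]-2,3-dihydro-1H-isoindol-1-one F4. One treatment with 1 M aqueous HCl in THF should then remove the sulfinyl group and the ethyl group together and give 21.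

3. Step 8. The acid may cyclise a prenyl group onto the enol oxygen, induce a dienone–phenol-type migration, or ionise the bond between C3 and the dione and so erode the stereocentre. Fallback: the enol is unveiled with fluoride from a silyl enol ether. It sets out from 12 and comes back at 21.
   - Ethynylmagnesium bromide (CH2Cl2, −78 °C) should add to 12 in the same sense as in step 5 and give methyl 2-[(1R)-1-{[(S)-2-methylpropane-2-sulfinyl]amino}prop-2-yn-1-yl]-3-methoxybenzoate F5.
   - HCl in methanol followed by Et3N should give (3R)-3-ethynyl-4-methoxy-2,3-dihydro-1H-isoindol-1-one F6.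
   - Double deprotonation (n-BuLi, 2 equiv, THF, −78 °C), oxidation of the acetylide to the ynolate with LiOOtBu and O-silylation with iPr3SiOTf should give (3R)-4-methoxy-3-({[tri(propan-2-yl)silyl]oxy}ethynyl)-2,3-dihydro-1H-isoindol-1-one F7.
   - Annulation of F7 with 9 (toluene, 80 °C) should give (3S)-4-methoxy-3-[4-methyl-5,5-bis(3-methylbut-2-en-1-yl)-6-oxo-2-{[tri(propan-2-yl)silyl]oxy}cyclohexa-1,3-dien-1-yl]-2,3-dihydro-1H-isoindol-1-one F8.
   - Bu4NF buffered with acetic acid (THF, 0 °C) should then give 21.

**Further compounds**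
F1 | step 7 | 3-ethoxy-5-methyl-6,6-bis(3-methylbut-2-en-1-yl)cyclohexa-2,4-dien-1-one | CCOC1=CC(=O)C(CC=C(C)C)(CC=C(C)C)C(C)=C1
F2 | step 7 | 3-hydroxy-5-methyl-6,6-bis(3-methylbut-2-en-1-yl)cyclohexa-2,4-dien-1-one | OC1=CC(=O)C(CC=C(C)C)(CC=C(C)C)C(C)=C1
F3 | step 7 | 3-hydroxy-4-methoxy-2,3-dihydro-1H-isoindol-1-one, racemic | COc1cccc2c1C(O)NC2=O
F4 | step 6 | (3S)-3-[2-ethoxy-4-methyl-5,5-bis(3-methylbut-2-en-1-yl)-6-oxocyclohexa-1,3-dien-1-yl]-4-methoxy-2-[(S)-2-methylpropane-2-sulfinyl]-2,3-dihydro-1H-isoindol-1-one | COc1cccc2c1[C@@H](C1=C(OCC)C=C(C)C(CC=C(C)C)(CC=C(C)C)C1=O)N([S@@](=O)C(C)(C)C)C2=O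
F5 | step 8 | methyl 2-[(1R)-1-{[(S)-2-methylpropane-2-sulfinyl]amino}prop-2-yn-1-yl]-3-methoxybenzoate | COC(=O)c1cccc(OC)c1[C@@H](C#C)N[S@@](=O)C(C)(C)C
F6 | step 8 | (3R)-3-ethynyl-4-methoxy-2,3-dihydro-1H-isoindol-1-one | COc1cccc2c1[C@@H](C#C)NC2=O
F7 | step 8 | (3R)-4-methoxy-3-({[tri(propan-2-yl)silyl]oxy}ethynyl)-2,3-dihydro-1H-isoindol-1-one | COc1cccc2c1[C@@H](C#CO[Si](C(C)C)(C(C)C)C(C)C)NC2=O
F8 | step 8 | (3S)-4-methoxy-3-[4-methyl-5,5-bis(3-methylbut-2-en-1-yl)-6-oxo-2-{[tri(propan-2-yl)silyl]oxy}cyclohexa-1,3-dien-1-yl]-2,3-dihydro-1H-isoindol-1-one | COc1cccc2c1[C@@H](C1=C(O[Si](C(C)C)(C(C)C)C(C)C)C=C(C)C(CC=C(C)C)(CC=C(C)C)C1=O)NC2=O
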